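**Retrosynthetic overview**

- The only stereocentre is disconnected last: target ⇒ fully aromatic methylene-bridged bis(acylphloroglucinol) + geranyl acetate, by enantioselective dearomative C-geranylation of ring B at its methyl-bearing carbon.
- The CH2 bridge ⇒ an ortho-quinone methide on the chromene half, stored as a chromene-fused 1,3,2-dioxaborin, + the one free ring carbon of methylphloroacetophenone.
- The chromene-fused dioxaborin ⇒ hexanoylphloroglucinol + formaldehyde + phenylboronic acid + prenal in one flask; the dioxaborin ring and the 2H-pyran ring form in the same operation, and the boron tether decides which oxygen closes the pyran.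
- Both six-membered carbocycles are bought (phloroglucinol, 2-methylphloroglucinol) and C-acylated.
- Ring order: dioxaborin ring, then pyran ring (same pot); the dioxaborin is opened in the union; ring B is dearomatised to the cyclohexadienone last.

Assumption: the acetyl-triketone ring is written throughout as the enol tautomer of the given SMILES (the R descriptor refers to it), and 2-methylphloroglucinol is taken as a catalogue chemical.

**Route**

Step 1
Reactants: 1 phloroglucinol (benzene-1,3,5-triol); 2 hexanoyl chloride
Product: 3 1-(2,4,6-trihydroxyphenyl)hexan-1-one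
Conditions: AlCl3 (3.5 equiv), PhNO2/CH2Cl2, 0 → 50 °C; ice/1 M HCl
Reagents that add atoms: none
Why: Friedel–Crafts acylation of the C3-symmetric, strongly activated triol; the chelated aryl ketone deactivates the ring so the reaction stops at the mono-ketone and no stereocentre is formed.

Step 2
Reactants: 3 1-(2,4,6-trihydroxyphenyl)hexan-1-one; 4 3-methylbut-2-enal (prenal)
Product: 7 chromene-fused 2-phenyl-4H-1,3,2-dioxaborin (cyclic phenylboronate across O5/6-CH2O of 1-[5,7-dihydroxy-6-(hydroxymethyl)-2,2-dimethyl-2H-chromen-8-yl]hexan-1-one; 7-OH free), via benzodioxaborin 5 (not isolated), via quinone methide dienone 6 (not isolated)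
Conditions: PhB(OH)2 (1.1 equiv), (CH2O)n (1.0 equiv), EtCO2H (0.2 equiv), toluene, reflux (Dean–Stark), 3 h; then 4 (1.5 equiv), PhB(OH)2 (1.0 equiv), reflux, 14 h; crystallisation
Reagents that add atoms: paraformaldehyde as formaldehyde C=O; phenylboronic acid OB(O)c1ccccc1
Why: Proposed new method: a Nagata-type boron-templated ortho-hydroxymethylation closes the dioxaborin ring through the unhindered, most acidic para-oxygen (the free ortho-oxygen is shielded by the pentyl side of the chelated ketone) to give 5, and in the same flask the boronic acid-mediated condensation of 4 at the last free ring carbon gives an alkenyl boronate that fragments to dienone 6 and closes by oxa-6π electrocyclisation, necessarily onto the oxygen next to the acyl group because the para-oxygen is held in the first ring; the closest known reactions are the phenol/formaldehyde/phenylboronic acid benzodioxaborin synthesis and the phenylboronic acid-mediated chromenylation of phenols with enals, here run in sequence in one pot, and no stereocentre is formed.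

Step 3
Reactants: 8 2-methylbenzene-1,3,5-triol (2-methylphloroglucinol); 9 acetyl chloride
Product: 10 1-(2,4,6-trihydroxy-3-methylphenyl)ethan-1-one
Conditions: AlCl3 (3.5 equiv), PhNO2/CH2Cl2, 0 → 40 °C; ice/1 M HCl
Reagents that add atoms: none
Why: Friedel–Crafts acylation at one of the two equivalent free ring carbons, stopping at the mono-ketone for the same deactivation reason as in step 1.

Step 4
Reactants: 7 chromene-fused 2-phenyl-4H-1,3,2-dioxaborin; 10 1-(2,4,6-trihydroxy-3-methylphenyl)ethan-1-one
Product: 11 1-{6-[(3-acetyl-2,4,6-trihydroxy-5-methylphenyl)methyl]-5,7-dihydroxy-2,2-dimethyl-2H-chromen-8-yl}hexan-1-one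
Conditions: 10 (1.2 equiv), NaOAc (0.2 equiv), 1,4-dioxane/H2O (4:1), 50 °C; dilute HCl, EtOAc
Reagents that add atoms: none
Why: Hydrolysis of the cyclic boronate in the wet medium unmasks a phloroglucinol-type 2-hydroxybenzyl alcohol that loses water to an ortho-quinone methide, which is captured in a Michael-type Friedel–Crafts alkylation by the single free ring carbon of 10; 7 has no free ring carbon so it cannot dimerise with itself, and no stereocentre is formed.

Step 5
Reactants: 11 1-{6-[(3-acetyl-2,4,6-trihydroxy-5-methylphenyl)methyl]-5,7-dihydroxy-2,2-dimethyl-2H-chromen-8-yl}hexan-1-one; 12 geranyl acetate [(2E)-3,7-dimethylocta-2,6-dien-1-yl acetate]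
Product: 13 (4R)-2-acetyl-6-[(8-hexanoyl-5,7-dihydroxy-2,2-dimethyl-2H-chromen-6-yl)methyl]-3,5-dihydroxy-4-methyl-4-[(2E)-3,7-dimethylocta-2,6-dien-1-yl]cyclohexa-2,5-dien-1-one (target)
Conditions: 12 (1.05 equiv), Pd2(dba)3·CHCl3 (2.5 mol %), DACH-phenyl Trost ligand (7.5 mol %, its enantiomer chosen for the R centre of 13), Et3N (2.2 equiv), degassed CH2Cl2, 0 °C → rt; 1 M HCl work-up
Reagents that add atoms: none
Why: Proposed new method: ionisation of 12 gives a geranyl-palladium π-allyl cation in the chiral pocket of the ligand, and the ring B phenoxide attacks its unsubstituted terminus (linear product, E-alkene kept) through the methyl-bearing carbon, the least hindered fully substituted site (the two carbons bearing the diarylmethane CH2 are shielded, O-allylation is reversible under the catalyst and the acidic triketone product is the sink), while the two faces of that carbon are told apart because one flank is the chelated acetyl side and the other the bulky benzyl side, which sets the R quaternary centre; the closest known reactions are the palladium/Trost-ligand intermolecular allylic dearomatisation of 1-alkyl-2-naphthols and the linear-selective palladium/Trost-ligand geranylation of 3-alkyloxindoles.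

**Compound list**

1 | phloroglucinol (benzene-1,3,5-triol) | Oc1cc(O)cc(O)c1 | starting material
2 | hexanoyl chloride | CCCCCC(Cl)=O | starting material
3 | 1-(2,4,6-trihydroxyphenyl)hexan-1-one | CCCCCC(=O)c1c(O)cc(O)cc1O | intermediate
4 | 3-methylbut-2-enal (prenal) | CC(C)=CC=O | starting material
5 | 1-(5,7-dihydroxy-2-phenyl-4H-1,3,2-benzodioxaborin-6-yl)hexan-1-one (not isolated) | CCCCCC(=O)c1c(O)cc2OB(c3ccccc3)OCc2c1O | intermediate
6 | 1-[5-hydroxy-8-(3-methylbut-2-en-1-ylidene)-7-oxo-2-phenyl-7,8-dihydro-4H-1,3,2-benzodioxaborin-6-yl]hexan-1-one, the quinone methide dienone (not isolated) | CCCCCC(=O)C1=C(O)C2=C(OB(c3ccccc3)OC2)C(=CC=C(C)C)C1=O | intermediate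
7 | chromene-fused 2-phenyl-4H-1,3,2-dioxaborin: cyclic phenylboronate across O5 and the 6-CH2O of 1-[5,7-dihydroxy-6-(hydroxymethyl)-2,2-dimethyl-2H-chromen-8-yl]hexan-1-one | CCCCCC(=O)c1c(O)c2COB(c3ccccc3)Oc2c2C=CC(C)(C)Oc12 | intermediate
8 | 2-methylbenzene-1,3,5-triol (2-methylphloroglucinol) | Cc1c(O)cc(O)cc1O | starting material
9 | acetyl chloride | CC(Cl)=O | starting material
10 | 1-(2,4,6-trihydroxy-3-methylphenyl)ethan-1-one | CC(=O)c1c(O)cc(O)c(C)c1O | intermediate
11 | 1-{6-[(3-acetyl-2,4,6-trihydroxy-5-methylphenyl)methyl]-5,7-dihydroxy-2,2-dimethyl-2H-chromen-8-yl}hexan-1-one | CCCCCC(=O)c1c(O)c(Cc2c(O)c(C)c(O)c(C(C)=O)c2O)c(O)c2C=CC(C)(C)Oc12 | intermediate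
12 | geranyl acetate, (2E)-3,7-dimethylocta-2,6-dien-1-yl acetate | CC(=O)OC/C=C(\C)CCC=C(C)C | starting material
13 | (4R)-2-acetyl-6-[(8-hexanoyl-5,7-dihydroxy-2,2-dimethyl-2H-chromen-6-yl)methyl]-3,5-dihydroxy-4-methyl-4-[(2E)-3,7-dimethylocta-2,6-dien-1-yl]cyclohexa-2,5-dien-1-one (CNP0319887.1) | CCCCCC(=O)c1c(O)c(CC2=C(O)[C@@](C)(C/C=C(\C)CCC=C(C)C)C(O)=C(C(C)=O)C2=O)c(O)c2c1OC(C)(C)C=C2 | target

**Step count**

- Total steps: 5.
- Longest linear sequence: 4 (steps 1, 2, 4, 5); step 3 is a one-step branch.

**Three steps most likely to fail**

Step 2 (one-pot dioxaborin/pyran double ring closure). The risks are a second hydroxymethylation, methylene-bis homodimer from premature ionisation of 5, and boronate formation through the wrong oxygen, which would lead to the 6-acyl chromene isomer. The fallback sets out from 3 and comes back at 11. 3 is condensed with 4 under ethylenediammonium diacetate catalysis (toluene, 90 °C; Knoevenagel/oxa-6π) with no boron. 1-(5,7-Dihydroxy-2,2-dimethyl-2H-chromen-8-yl)hexan-1-one F1 is separated from its 6-hexanoyl isomer, which is re-equilibrated in hot pyridine and recycled. Mannich aminomethylation of the one free ring carbon (aqueous CH2O, Me2NH, EtOH, rt) gives 1-{6-[(dimethylamino)methyl]-5,7-dihydroxy-2,2-dimethyl-2H-chromen-8-yl}hexan-1-one F2. Heating F2 with 10 in dioxane at 90 °C expels dimethylamine, generates the same quinone methide and gives 11.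

Step 5 (late-stage enantioselective dearomative geranylation). The risks are low enantioselectivity and attack at the other hindered ring carbons or on oxygen. The sense of induction is checked on the first run (CD or X-ray of a derivative). The fallback sets out from 11 and comes back at 13. Uncatalysed C-geranylation with geranyl bromide (NaOMe, MeOH, 0 °C) gives the racemate of the target F4. Salt formation with 1-phenylethylamine (whichever enantiomer crystallises first with 13) and fractional crystallisation gives the 1-phenylethylammonium salt of the target acid F5. Acidification (1 M HCl/EtOAc) returns 13.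

Step 4 (union through the boronate-derived quinone methide). The risks are sluggish unmasking and scrambling of the diarylmethane to homodimers. The fallback reverses the polarity of the union; it sets out from 10 (and from 3 for the nucleophile) and comes back at 11. 10 is aminomethylated at its free ring carbon (aqueous CH2O, Me2NH, EtOH, rt) to 1-{3-[(dimethylamino)methyl]-2,4,6-trihydroxy-5-methylphenyl}ethan-1-one F3. Heating F3 in dioxane at 90 °C with the chromene F1, made from 3 as described for step 2, generates the quinone methide on ring B instead. The free C6 carbon of F1 captures it to give 11.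

**Further compounds**

F1 | step 2 | 1-(5,7-dihydroxy-2,2-dimethyl-2H-chromen-8-yl)hexan-1-one | CCCCCC(=O)c1c(O)cc(O)c2C=CC(C)(C)Oc12
F2 | step 2 | 1-{6-[(dimethylamino)methyl]-5,7-dihydroxy-2,2-dimethyl-2H-chromen-8-yl}hexan-1-one | CCCCCC(=O)c1c(O)c(CN(C)C)c(O)c2C=CC(C)(C)Oc12
F3 | step 4 | 1-{3-[(dimethylamino)methyl]-2,4,6-trihydroxy-5-methylphenyl}ethan-1-one | CC(=O)c1c(O)c(C)c(O)c(CN(C)C)c1O
F4 | step 5 | racemate of the target (quaternary centre undefined) | CCCCCC(=O)c1c(O)c(CC2=C(O)C(C)(C/C=C(\C)CCC=C(C)C)C(O)=C(C(C)=O)C2=O)c(O)c2c1OC(C)(C)C=C2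
F5 | step 5 | 1-phenylethylammonium salt of the target acid (hand of the amine not drawn) | CCCCCC(=O)c1c(O)c(CC2=C(O)[C@@](C)(C/C=C(\C)CCC=C(C)C)C([O-])=C(C(C)=O)C2=O)c(O)c2c1OC(C)(C)C=C2.CC([NH3+])c1ccccc1
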